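**Retrosynthetic overview**

1. Target ⇐ catalyst-controlled epoxidation of the 1(10)-E alkene ⇐ methyl cross-coupling and C8 acylation of an alkenylstannane ⇐ trans-hydrostannation of a ten-membered cycloalkyne lactone.
2. Ten-membered ring ⇐ four-carbon ring expansion: Grob-type fragmentation of a fused decalin β-hydroxy ketone through its enol triflate (cleaves the C1–C6 fusion bond, gives C1≡C10 and the C6 enone).
3. Decalin ⇐ 3-methylcyclohex-2-en-1-one (ring A; brings the Z-C4=C5 unit and its methyl) plus a C7–C10 aldehyde, joined by aldol (C1–C10) and intramolecular indium allylation (C6–C7, closes ring B).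
4. C7–C10 aldehyde ⇐ D-threitol acetonide (C8 and C9 stereocentres) plus methyl acrylate (C11–C13) by a Morita–Baylis–Hillman reaction.
5. Ring order: ring A (bought) → ring B (step 8) → ten-membered ring by fragmentation (step 10) → γ-lactone (step 11) → epoxide (step 15).

Assumption: compound 1 is counted as threitol (eight non-hydrogen atoms) carrying an acetonide protecting group; it is sold in this form.

Locants used in names: C1–C10 are the carbons of the final ten-membered ring. The lactone oxygen is on C6, C7 carries C11(=C13H2)–C12(=O), the ester is on C8, the hydroxyl on C9, the epoxide spans C1/C10, C14 is the methyl on C10 and C15 the methyl on C4. The target is (1R,6S,7S,8R,9S,10R).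

**Step 1**
Reactants: 1 (4R,5R)-2,2-dimethyl-1,3-dioxolane-4,5-dimethanol
Product: 2 {(4R,5R)-5-[(tert-butyldimethylsilyloxy)methyl]-2,2-dimethyl-1,3-dioxolan-4-yl}methanol
Conditions: NaH (1.0 equiv), THF, 0 °C; TBSCl, 0 → 25 °C
Reagents that add atoms: tert-butyldimethylsilyl chloride, CC(C)(C)[Si](C)(C)Cl
Why: Monosilylation of a C2-symmetric diol through its monosodium alkoxide (Williamson-type O-silylation) gives one product whichever end reacts; C8 and C9 come from the chiral pool and are not touched.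

**Step 2**
Reactants: 2 {(4R,5R)-5-[(tert-butyldimethylsilyloxy)methyl]-2,2-dimethyl-1,3-dioxolan-4-yl}methanol
Product: 3 (4S,5R)-5-[(tert-butyldimethylsilyloxy)methyl]-2,2-dimethyl-1,3-dioxolane-4-carbaldehyde
Conditions: Dess–Martin periodinane, CH2Cl2, 0 → 25 °C
Reagents that add atoms: none
Why: Dess–Martin oxidation of the primary alcohol is non-basic, so the α-alkoxy stereocentre (C8) is not epimerised.

**Step 3**
Reactants: 3 (4S,5R)-5-[(tert-butyldimethylsilyloxy)methyl]-2,2-dimethyl-1,3-dioxolane-4-carbaldehyde; 4 methyl acrylate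
Product: 5 methyl 2-[{(4R,5R)-5-[(tert-butyldimethylsilyloxy)methyl]-2,2-dimethyl-1,3-dioxolan-4-yl}(hydroxy)methyl]prop-2-enoate (both carbinol epimers)
Conditions: DABCO (0.5 equiv), MeOH (1 equiv), neat 4 (5 equiv), 25 °C, 72 h
Reagents that add atoms: none
Why: The Morita–Baylis–Hillman reaction joins C7 to C11; the new carbinol centre forms as a mixture, which does not matter because C7 becomes an sp2 allyl terminus in step 8.

**Step 4**
Reactants: 5 methyl 2-[{(4R,5R)-5-[(tert-butyldimethylsilyloxy)methyl]-2,2-dimethyl-1,3-dioxolan-4-yl}(hydroxy)methyl]prop-2-enoate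
Product: 6 methyl 2-[(acetyloxy){(4R,5R)-5-[(tert-butyldimethylsilyloxy)methyl]-2,2-dimethyl-1,3-dioxolan-4-yl}methyl]prop-2-enoate
Conditions: Ac2O, pyridine, DMAP (5 mol %), CH2Cl2, 0 °C
Reagents that add atoms: acetic anhydride, CC(=O)OC(C)=O
Why: DMAP-catalysed acetylation gives the allylic acetate needed for the umpoled allylation; unlike the allylic bromide it tolerates the lithium enolate of step 7.

**Step 5**
Reactants: 6 methyl 2-[(acetyloxy){(4R,5R)-5-[(tert-butyldimethylsilyloxy)methyl]-2,2-dimethyl-1,3-dioxolan-4-yl}methyl]prop-2-enoate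
Product: 7 methyl 2-{(acetyloxy)[(4R,5R)-5-(hydroxymethyl)-2,2-dimethyl-1,3-dioxolan-4-yl]methyl}prop-2-enoate
Conditions: HF·pyridine, THF, 0 → 25 °C
Reagents that add atoms: none
Why: Fluoride-mediated cleavage of the silyl ether leaves the acetate, acetonide and acrylate intact.

**Step 6**
Reactants: 7 methyl 2-{(acetyloxy)[(4R,5R)-5-(hydroxymethyl)-2,2-dimethyl-1,3-dioxolan-4-yl]methyl}prop-2-enoate
Product: 8 methyl 2-{(acetyloxy)[(4R,5S)-5-formyl-2,2-dimethyl-1,3-dioxolan-4-yl]methyl}prop-2-enoate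
Conditions: Dess–Martin periodinane, CH2Cl2, 0 °C
Reagents that add atoms: none
Why: Dess–Martin oxidation gives the C10 aldehyde without epimerising C9; the aldehyde is used at once.

**Step 7**
Reactants: 9 3-methylcyclohex-2-en-1-one; 8 methyl 2-{(acetyloxy)[(4R,5S)-5-formyl-2,2-dimethyl-1,3-dioxolan-4-yl]methyl}prop-2-enoate
Product: 11 methyl 2-{(acetyloxy)[(4R,5R)-5-[hydroxy(4-methyl-2-oxocyclohex-3-en-1-yl)methyl]-2,2-dimethyl-1,3-dioxolan-4-yl]methyl}prop-2-enoate (diastereomer mixture at C1, C10 and the acetoxy carbon), via lithium dienolate 10 (not isolated)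
Conditions: LiN(i-Pr)2, THF, −78 °C; then 8, −78 °C, 15 min; H2O
Reagents that add atoms: none
Why: Kinetic deprotonation gives the cross-conjugated dienolate, whose aldol addition to the aldehyde forms C1–C10; the new centres at C1 and C10 form unselectively but both are erased in steps 9 and 10.

**Step 8**
Reactants: 11 methyl 2-{(acetyloxy)[(4R,5R)-5-[hydroxy(4-methyl-2-oxocyclohex-3-en-1-yl)methyl]-2,2-dimethyl-1,3-dioxolan-4-yl]methyl}prop-2-enoate
Product: 13 methyl 6,10-dihydroxy-8,9-(isopropylidenedioxy)-14-nor-1,6-cyclogermacra-4,11(13)-dien-12-oate (decalin: ring A = C1–C2–C3–C4(Me)=C5–C6(OH), ring B = C6–C7–C8–C9–C10(OH)–C1; C7, C8, C9 as in the target; mixture at C1, C6, C10), via allylindium iodide acetate 12 (not isolated)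
Conditions: Pd(PPh3)4 (5 mol %), InI (1.5 equiv), THF, 25 °C; H2O
Reagents that add atoms: none
Why: Palladium-catalysed, InI-mediated umpolung of the allylic acetate gives an allylindium that adds intramolecularly to the ring ketone (Barbier-type carbonyl allylation through a chair transition state) and closes ring B. C7 is set with its 1-(methoxycarbonyl)vinyl group equatorial, trans to the C8–O bond of the trans-acetonide; C6 is formed here and erased later.

**Step 9**
Reactants: 13 methyl 6,10-dihydroxy-8,9-(isopropylidenedioxy)-14-nor-1,6-cyclogermacra-4,11(13)-dien-12-oate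
Product: 14 methyl 6-hydroxy-8,9-(isopropylidenedioxy)-10-oxo-14-nor-1,6-cyclogermacra-4,11(13)-dien-12-oate
Conditions: Dess–Martin periodinane, CH2Cl2, 0 °C
Reagents that add atoms: none
Why: Dess–Martin oxidation converts only the secondary C10 alcohol; the tertiary C6 alcohol cannot react, and the C10 epimers converge.

**Step 10**
Reactants: 14 methyl 6-hydroxy-8,9-(isopropylidenedioxy)-10-oxo-14-nor-1,6-cyclogermacra-4,11(13)-dien-12-oate
Product: 16 methyl (4Z)-8,9-(isopropylidenedioxy)-6-oxo-14-norgermacra-4,11(13)-dien-1(10)-yn-12-oate (ten-membered cycloalkynone), via enol triflate alkoxide 15 (not isolated)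
Conditions: KN(SiMe3)2 (2.1 equiv), THF, −78 °C; PhNTf2 (1.1 equiv), −78 → 0 °C; pH 7 buffer
Reagents that add atoms: none
Why: Proposed new method: double deprotonation gives the C6 alkoxide and the C1=C10 enolate (enolisation toward C9 would flatten a trans-fused acetonide carbon); O-triflation then places the C10–OTf bond trans across C1=C10, antiperiplanar to the fusion bond C1–C6, so the alkoxide expels triflate in a Grob-type fragmentation that cleaves C1–C6 and expands ring A by four carbons to the ten-membered C1≡C10 cycloalkyne with C6 returned as the Z-enone carbonyl. The closest known reactions are the nucleophile-triggered fragmentation of vinylogous acyl triflates to acyclic alkynyl ketones and the Eschenmoser–Tanabe fragmentation, neither shown for an enol triflate of a fused aldol giving a medium-ring cycloalkyne; no stereocentre is formed, C1, C6 and C10 are erased and all diastereomers of 14 converge.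

**Step 11**
Reactants: 16 methyl (4Z)-8,9-(isopropylidenedioxy)-6-oxo-14-norgermacra-4,11(13)-dien-1(10)-yn-12-oate
Product: 18 (4Z)-8,9-dihydroxy-14-norgermacra-4,11(13)-dien-1(10)-yn-12,6-olide (6,7-cis lactone; C6–C9 as in the target), via allylic alcohol 17 (not isolated)
Conditions: NaBH4, CeCl3·7H2O, MeOH, −78 °C; then TsOH·H2O (20 mol %), MeOH–H2O, 40 °C
Reagents that add atoms: none
Why: Luche 1,2-reduction of the enone, with hydride adding to the carbonyl face anti to the C7 substituent (Felkin–Anh, peripheral attack), sets C6 (6S); acid then closes the cis-fused α-methylene-γ-lactone and hydrolyses the acetonide.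

**Step 12**
Reactants: 18 (4Z)-8,9-dihydroxy-14-norgermacra-4,11(13)-dien-1(10)-yn-12,6-olide
Product: 19 (1(10)Z,4Z)-8,9-dihydroxy-10-(tributylstannyl)-14-norgermacra-1(10),4,11(13)-trien-12,6-olide
Conditions: Bu3SnH (1.1 equiv), [Cp*RuCl]4 (3 mol %), CH2Cl2, 25 °C
Reagents that add atoms: tributyltin hydride, CCCC[SnH](CCCC)CCCC
Why: Hydroxyl-directed ruthenium-catalysed trans-hydrostannation puts tin on the alkyne carbon next to the C9 hydroxyl (C10) and hydrogen on C1 by anti addition, which fixes C2 and C9 trans across the new double bond.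

**Step 13**
Reactants: 19 (1(10)Z,4Z)-8,9-dihydroxy-10-(tributylstannyl)-14-norgermacra-1(10),4,11(13)-trien-12,6-olide; 20 2-methylpropanoyl chloride
Product: 21 (1(10)Z,4Z)-9-hydroxy-8-(2-methylpropanoyloxy)-10-(tributylstannyl)-14-norgermacra-1(10),4,11(13)-trien-12,6-olide
Conditions: 20 (1.05 equiv), pyridine, CH2Cl2, −40 °C
Reagents that add atoms: none
Why: Site-selective O-acylation; the C9 hydroxyl is shielded by the adjacent tributylstannyl-bearing alkene carbon, so the acid chloride takes the C8 hydroxyl, and no stereocentre changes.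

**Step 14**
Reactants: 21 (1(10)Z,4Z)-9-hydroxy-8-(2-methylpropanoyloxy)-10-(tributylstannyl)-14-norgermacra-1(10),4,11(13)-trien-12,6-olide
Product: 22 (1(10)E,4Z)-9-hydroxy-8-(2-methylpropanoyloxy)germacra-1(10),4,11(13)-trien-12,6-olide
Conditions: MeI, Pd(PPh3)4 (10 mol %), Cu(O2CC4H3S) (copper thiophene-2-carboxylate, 1.5 equiv), [Bu4N][Ph2PO2], DMF, 25 °C
Reagents that add atoms: iodomethane, CI
Why: Copper-assisted Stille methyl cross-coupling replaces tin by methyl with retention, giving the E-trisubstituted C1=C10 alkene; the free C9 hydroxyl helps the tin-to-copper exchange.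

**Step 15**
Reactants: 22 (1(10)E,4Z)-9-hydroxy-8-(2-methylpropanoyloxy)germacra-1(10),4,11(13)-trien-12,6-olide
Product: 23 CNP0110853.1, (1R,6S,7S,8R,9S,10R,4Z)-1,10-epoxy-9-hydroxy-8-(2-methylpropanoyloxy)germacra-4,11(13)-dien-12,6-olide
Conditions: D-fructose-derived Shi ketone (30 mol %), KHSO5 (as 2KHSO5·KHSO4·K2SO4), pH 8 buffer, Bu4NHSO4 (cat.), MeCN–CH2(OMe)2–H2O, 0 °C
Reagents that add atoms: potassium peroxymonosulfate, [K+].[O-]S(=O)(=O)OO
Why: Shi asymmetric epoxidation of the E-trisubstituted alkene through the spiro dioxirane transition state sets C1 and C10 (1R,10R) under catalyst control; the Z-alkene next to the lactone oxygen and the electron-poor methylene lactone react more slowly.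

**Compound list**

1 | (4R,5R)-2,2-dimethyl-1,3-dioxolane-4,5-dimethanol (2,3-O-isopropylidene-D-threitol) | OC[C@H]1OC(C)(C)O[C@@H]1CO | starting material
2 | {(4R,5R)-5-[(tert-butyldimethylsilyloxy)methyl]-2,2-dimethyl-1,3-dioxolan-4-yl}methanol | OC[C@H]1OC(C)(C)O[C@@H]1CO[Si](C)(C)C(C)(C)C | intermediate
3 | (4S,5R)-5-[(tert-butyldimethylsilyloxy)methyl]-2,2-dimethyl-1,3-dioxolane-4-carbaldehyde | O=C[C@H]1OC(C)(C)O[C@@H]1CO[Si](C)(C)C(C)(C)C | intermediate
4 | methyl acrylate | C=CC(=O)OC | starting material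
5 | methyl 2-[{(4R,5R)-5-[(tert-butyldimethylsilyloxy)methyl]-2,2-dimethyl-1,3-dioxolan-4-yl}(hydroxy)methyl]prop-2-enoate | C=C(C(=O)OC)C(O)[C@H]1OC(C)(C)O[C@@H]1CO[Si](C)(C)C(C)(C)C | intermediate
6 | methyl 2-[(acetyloxy){(4R,5R)-5-[(tert-butyldimethylsilyloxy)methyl]-2,2-dimethyl-1,3-dioxolan-4-yl}methyl]prop-2-enoate | C=C(C(=O)OC)C(OC(C)=O)[C@H]1OC(C)(C)O[C@@H]1CO[Si](C)(C)C(C)(C)C | intermediate
7 | methyl 2-{(acetyloxy)[(4R,5R)-5-(hydroxymethyl)-2,2-dimethyl-1,3-dioxolan-4-yl]methyl}prop-2-enoate | C=C(C(=O)OC)C(OC(C)=O)[C@H]1OC(C)(C)O[C@@H]1CO | intermediate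
8 | methyl 2-{(acetyloxy)[(4R,5S)-5-formyl-2,2-dimethyl-1,3-dioxolan-4-yl]methyl}prop-2-enoate | C=C(C(=O)OC)C(OC(C)=O)[C@H]1OC(C)(C)O[C@@H]1C=O | intermediate
9 | 3-methylcyclohex-2-en-1-one | CC1=CC(=O)CCC1 | starting material
10 | lithium 5-methylcyclohexa-1,5-dien-1-olate (cross-conjugated dienolate of 9) | [Li+].[O-]C1=CCCC(C)=C1 | intermediate
11 | methyl 2-{(acetyloxy)[(4R,5R)-5-[hydroxy(4-methyl-2-oxocyclohex-3-en-1-yl)methyl]-2,2-dimethyl-1,3-dioxolan-4-yl]methyl}prop-2-enoate | CC1=CC(=O)C(CC1)C(O)[C@H]2OC(C)(C)O[C@@H]2C(OC(C)=O)C(=C)C(=O)OC | intermediate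
12 | allylindium iodide acetate from 11 (indium on C13, C7=C11 double bond) | CC1=CC(=O)C(CC1)C(O)[C@H]2OC(C)(C)O[C@@H]2C=C(C[In](I)OC(C)=O)C(=O)OC | intermediate
13 | methyl 6,10-dihydroxy-8,9-(isopropylidenedioxy)-14-nor-1,6-cyclogermacra-4,11(13)-dien-12-oate | COC(=O)C(=C)[C@@H]1[C@H]2OC(C)(C)O[C@@H]2C(O)C3CCC(C)=CC13O | intermediate
14 | methyl 6-hydroxy-8,9-(isopropylidenedioxy)-10-oxo-14-nor-1,6-cyclogermacra-4,11(13)-dien-12-oate | COC(=O)C(=C)[C@@H]1[C@H]2OC(C)(C)O[C@@H]2C(=O)C3CCC(C)=CC13O | intermediate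
15 | potassium C6-alkoxide of the C1=C10 enol triflate of 14 | COC(=O)C(=C)[C@@H]1[C@H]2OC(C)(C)O[C@@H]2C(OS(=O)(=O)C(F)(F)F)=C3CCC(C)=CC13[O-].[K+] | intermediate
16 | methyl (4Z)-8,9-(isopropylidenedioxy)-6-oxo-14-norgermacra-4,11(13)-dien-1(10)-yn-12-oate | COC(=O)C(=C)[C@@H]1[C@H]2OC(C)(C)O[C@@H]2C#CCC/C(C)=C\C1=O | intermediate
17 | methyl (4Z,6S)-6-hydroxy-8,9-(isopropylidenedioxy)-14-norgermacra-4,11(13)-dien-1(10)-yn-12-oate | COC(=O)C(=C)[C@@H]1[C@H]2OC(C)(C)O[C@@H]2C#CCC/C(C)=C\[C@@H]1O | intermediate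
18 | (4Z)-8,9-dihydroxy-14-norgermacra-4,11(13)-dien-1(10)-yn-12,6-olide | C=C1C(=O)O[C@H]2/C=C(/C)CCC#C[C@@H](O)[C@H](O)[C@@H]12 | intermediate
19 | (1(10)Z,4Z)-8,9-dihydroxy-10-(tributylstannyl)-14-norgermacra-1(10),4,11(13)-trien-12,6-olide | C=C1C(=O)O[C@H]2/C=C(/C)CC/C=C(\[Sn](CCCC)(CCCC)CCCC)[C@@H](O)[C@H](O)[C@@H]12 | intermediate
20 | 2-methylpropanoyl chloride | CC(C)C(Cl)=O | starting material
21 | (1(10)Z,4Z)-9-hydroxy-8-(2-methylpropanoyloxy)-10-(tributylstannyl)-14-norgermacra-1(10),4,11(13)-trien-12,6-olide | C=C1C(=O)O[C@H]2/C=C(/C)CC/C=C(\[Sn](CCCC)(CCCC)CCCC)[C@@H](O)[C@H](OC(=O)C(C)C)[C@@H]12 | intermediate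
22 | (1(10)E,4Z)-9-hydroxy-8-(2-methylpropanoyloxy)germacra-1(10),4,11(13)-trien-12,6-olide | C=C1C(=O)O[C@H]2/C=C(/C)CC/C=C(\C)[C@@H](O)[C@H](OC(=O)C(C)C)[C@@H]12 | intermediate
23 | CNP0110853.1 | C=C1C(=O)O[C@H]2/C=C(/C)CC[C@H]3O[C@]3(C)[C@@H](O)[C@H](OC(=O)C(C)C)[C@@H]12 | target

**Step count and risks**

Total: 15 steps. Longest linear sequence: 15 steps (1 → 23); compounds 9 and 20 enter at steps 7 and 13. There is one protecting-group pair (TBS on and off), the acetonide is bought in place, and the isobutyrate is introduced as itself. All 15 skeletal carbons come from 1, 4, 9 and iodomethane.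

The three steps most likely to fail:

- **Step 10 (the proposed new ring expansion).** Risks are enolisation toward C9, lactonisation of the C6 alkoxide onto the ester before fragmentation, and base-induced epimerisation of C7 in the product. The fallback uses known chemistry, sets out from 14 and comes back at 16. The tertiary aldol 14 is dehydrated (MsCl, Et3N, then DBU) to the fused dienone F1. Nucleophilic epoxidation of its ring-fusion C1=C6 bond (t-BuOOH, benzyltrimethylammonium hydroxide) gives the epoxy ketone F2. TsNHNH2 in AcOH–CH2Cl2 gives the tosylhydrazone F3, which undergoes the Eschenmoser–Tanabe fragmentation to the same cycloalkynone 16.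

- **Step 11 (C6 configuration and lactone position).** Hydride may add from the other face, and the freed C8 hydroxyl can compete for the lactone carbonyl. The fallback sets out from 16 and comes back at 18. If the reduction gives the 6-epimeric alcohol F4, it is saponified (LiOH, THF–H2O) to the hydroxy acid F5. Mitsunobu lactonisation (PPh3, DIAD) then closes the γ-lactone with inversion at the allylic C6 carbinol to give the acetonide lactone F6, so the lactone is already fixed on C6 before the acetonide is removed. TsOH·H2O in aqueous MeOH then gives 18.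

- **Step 13 (site-selective acylation).** The two secondary hydroxyls may not be differentiated well enough, and the acyl group can migrate. The fallback sets out from 19 and comes back at 22. The order is changed: the Stille conditions of step 14 applied to 19 give the methylated diol F7. Bu2SnO (toluene, reflux) converts it into the stannylene acetal F8. Treatment with 20 at 0 °C then acylates the less hindered, non-allylic C8 oxygen to give 22.

**Further compounds**

F1 | step 10 | methyl 8,9-(isopropylidenedioxy)-10-oxo-14-nor-1,6-cyclogermacra-1(6),4,11(13)-trien-12-oate (fused dienone) | COC(=O)C(=C)[C@@H]1[C@H]2OC(C)(C)O[C@@H]2C(=O)C3=C1C=C(C)CC3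
F2 | step 10 | methyl 1,6-epoxy-8,9-(isopropylidenedioxy)-10-oxo-14-nor-1,6-cyclogermacra-4,11(13)-dien-12-oate (epoxy ketone) | COC(=O)C(=C)[C@@H]1[C@H]2OC(C)(C)O[C@@H]2C(=O)C34OC13C=C(C)CC4
F3 | step 10 | C10 tosylhydrazone of F2 | COC(=O)C(=C)[C@@H]1[C@H]2OC(C)(C)O[C@@H]2C(=NNS(=O)(=O)c5ccc(C)cc5)C34OC13C=C(C)CC4
F4 | step 11 | methyl (4Z,6R)-6-hydroxy-8,9-(isopropylidenedioxy)-14-norgermacra-4,11(13)-dien-1(10)-yn-12-oate (6-epimer of 17) | COC(=O)C(=C)[C@@H]1[C@H]2OC(C)(C)O[C@@H]2C#CCC/C(C)=C\[C@H]1O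
F5 | step 11 | (4Z,6R)-6-hydroxy-8,9-(isopropylidenedioxy)-14-norgermacra-4,11(13)-dien-1(10)-yn-12-oic acid | OC(=O)C(=C)[C@@H]1[C@H]2OC(C)(C)O[C@@H]2C#CCC/C(C)=C\[C@H]1O
F6 | step 11 | (4Z)-8,9-(isopropylidenedioxy)-14-norgermacra-4,11(13)-dien-1(10)-yn-12,6-olide (6,7-cis) | C=C1C(=O)O[C@H]2/C=C(/C)CCC#C[C@H]3OC(C)(C)O[C@@H]3[C@@H]12
F7 | step 13 | (1(10)E,4Z)-8,9-dihydroxygermacra-1(10),4,11(13)-trien-12,6-olide | C=C1C(=O)O[C@H]2/C=C(/C)CC/C=C(\C)[C@@H](O)[C@H](O)[C@@H]12
F8 | step 13 | 8,9-O-dibutylstannylene acetal of F7 | C=C1C(=O)O[C@H]2/C=C(/C)CC/C=C(\C)[C@H]3O[Sn](CCCC)(CCCC)O[C@@H]3[C@@H]12
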